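All runs are calculated from invented constants, noise included.

Theta carries 0.600 equiv of coupling partner against 0.150 equiv in eta, and theta goes from 35 °C to 95 °C at 80 min while eta stays at 35 °C, so the question for the next run is how much starting material ends as target rather than going elsewhere.

all flasks: starting material 0.025 M; free catalyst 0.78 mol%
- south-east: second substrate 1 equiv; coupling partner 0.19 equiv; temperature 50 °C; run made earlier
- west: second substrate 1 equiv; coupling partner 0.27 equiv; temperature 83 °C; run made earlier
- north: second substrate 1 equiv; coupling partner 0.64 equiv; temperature 50 °C; run made earlier
- eta: second substrate 1.00 equiv; coupling partner 0.150 equiv; at 35 °C throughout; time 2.5 h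
- theta: second substrate 1.00 equiv; coupling partner 0.600 equiv; at 35 °C until 80 min, from then on at 95 °C; time 2.5 h

- south-east (time / min: target / %, starting material / %): 6.00: 2.1, 80.5; 12.0: 6.1, 66.4; 20.0: 8.0, 53.9; 40.0: 13.0, 37.4; 80.0: 14.5, 22.1
- west (time / min: target / %, starting material / %): 1.00: 4.9, 80.0; 2.50: 10.0, 59.5; 4.00: 15.1, 46.7; 8.00: 20.5, 30.7; 15.0: 23.6, 19.4
- north (time / min: target / %, starting material / %): 6.00: 8.6, 76.3; 20.0: 20.5, 45.9; 40.0: 31.1, 27.5; 60.0: 35.8, 19.2; 80.0: 38.1, 15.3

(each reading ± 0.5 percentage points)

- which of the two ends with the higher amount of target, in percent of the starting material charged ("neither" if they lie within 2 percentage points) (eta / theta / neither)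
- target at the end, in percent of the starting material charged, eta
- target at the end, in percent of the starting material charged, theta

- the analysis behind the earlier runs scatters by 0.5 percentage points, standard deviation

In the north run at 80.0 min, 15.3% of the starting material remains, yet target stands at 38.1%. Call the capture the target made per starting material consumed, divided by the equivalents of coupling partner charged, the limiting reagent in these recipes. The north run reads 0.703 at its last reading, and the south-east run, at the same temperature with less partner, reads 0.980. The west run reads 1.08, higher than the south-east run, but the two differ in temperature and in partner charge.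

Theta's partner charge lies nearest the north run's, so my own reckoning takes the north capture. The west run kept 19.4% after 15.0 min at 83 °C, while theta has 70.0 min at 95 °C, a longer time, so I count its starting material as fully consumed. That gives 42.2% target. Eta, reckoned with the south-east capture and the same full consumption, gives 14.7%, less than the figure for theta. That count is generous for eta, since the south-east run, warmer, still held 22.1% of its starting material at 80.0 min. So theta is the run to make, with the switch kept.

The forecast also names theta, with eta at 8.1% (6.5% to 9.8%) and theta at 49% (43% to 54%), on the ground that “Target therefore has the higher activation energy”. Its theta stands above my reckoning.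

Theta ends at 41.8% and eta at 9.66%, so theta holds more.

    starting material + free catalyst ⇌ catalyst intermediate A (K = 620 /M, k = 77.0 /M/min, Ea = 64.0 kJ/mol, ΔH = 2.00 kJ/mol)
    coupling partner + catalyst intermediate A → free catalyst + target (k = 88.0 /M/min, Ea = 52.0 kJ/mol)
    second substrate + free catalyst ⇌ catalyst intermediate B (K = 28.0 /M, k = 63.0 /M/min, Ea = 56.0 kJ/mol, ΔH = −44.0 kJ/mol)
    coupling partner + catalyst intermediate B → free catalyst + second product (k = 250 /M/min, Ea = 46.0 kJ/mol)
    2 starting material → self-condensation product (k = 0.270 /M/min, Ea = 51.0 kJ/mol)
    catalyst intermediate B → spent catalyst (k = 0.0140 /min, Ea = 92.0 kJ/mol)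
    (constants at 35 °C)

In theta, self-condensation product holds 55.5% of the starting material charged at 2.50 h. With 2.69% of the starting material left, theta's capture comes to 0.715, close to the north reading of 0.703. Eta's recipe run at 60 °C still holds 9.4% of its starting material unbound at the end, so the south-east capture 0.980 gives 13.3% target there; that flask holds 13.6%.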